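**Plan**
Retrosynthesis: the free phenols go back to pivalates, the C4 carbinol to a ketone, and the ketone to its C3=C4 silyl enol ether. That dihydropyran is cut at C5–C6 and O1–C2 in one retro-[4+2], and the diene is then cut at its C2=C3 alkene (Wittig).
Enabling feature: in the oxane ring, O1 and the aryl-bearing C6 are the oxygen and carbon of a syringaldehyde carbonyl. C2–C3–C4(O)–C5 is a 2-oxygenated buta-1,3-diene with the arylethyl chain on its far terminus, and the cis C2/C6 pair is what an endo adduct delivers.
Forward: eugenol is taken in five steps to the silyloxydiene and syringaldehyde is esterified in one. The cycloaddition joins the halves and forms the only new ring; hydrolysis, reduction and ester cleavage finish the route.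
Stereochemistry: C2 and C6 are set together by the chiral chromium catalyst (aldehyde face and endo mode). C4 is set afterwards by axial hydride attack on the chair-locked ketone.

Key step: step 7

Numbering used throughout: O1, C2 (arylethyl chain), C3, C4 (oxygenated), C5, C6 (syringyl ring).
Catalyst: CrCl(C27H29NO2) is the chloro complex of trivalent chromium with the doubly deprotonated Schiff base of (1S,2R)-1-aminoindan-2-ol and 3-(1-adamantyl)-2-hydroxy-5-methylbenzaldehyde.
Assumption: the facial preference this catalyst family shows with other aldehydes points to the (1S,2R)-aminoindanol series for the (2S,6S) adduct; the antipodal ligand is equally available if the sense proves opposite.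

Step 1
Reactants: 1 eugenol
Product: 2 4-allyl-2-methoxyphenyl pivalate
Conditions: PivCl, Et3N, DMAP (cat.), CH2Cl2, 0 °C to rt
Reagents that add atoms: pivaloyl chloride, CC(C)(C)C(=O)Cl
Why: DMAP-catalysed O-acylation of the only nucleophilic site; the pivalate lacks α-hydrogens, so it is inert to the later silyl triflate/amine enolisation, and it is hindered enough to outlast borane, perborate and borohydride.

Step 2
Reactants: 2 4-allyl-2-methoxyphenyl pivalate
Product: 4 4-(3-hydroxypropyl)-2-methoxyphenyl pivalate, via B-alkyl-9-BBN adduct 3 (not isolated)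
Conditions: 9-BBN, THF, 0 °C to rt; then NaBO3·4H2O, H2O, rt
Reagents that add atoms: 9-borabicyclo[3.3.1]nonane, B1C2CCCC1CCC2 (its boron and carbons stay in 3 only); sodium perborate, [Na+].[O-]OB=O (hydroxyl oxygen of 4)
Why: Hydroboration–oxidation: the bulky dialkylborane places boron on the terminal carbon of the monosubstituted alkene and ignores the ester, and the mildly basic perborate oxidises the C–B bond under conditions a hindered aryl ester should tolerate.

Step 3
Reactants: 4 4-(3-hydroxypropyl)-2-methoxyphenyl pivalate
Product: 5 2-methoxy-4-(3-oxopropyl)phenyl pivalate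
Conditions: TEMPO (10 mol%), (diacetoxyiodo)benzene, CH2Cl2, rt
Reagents that add atoms: none
Why: Oxoammonium (TEMPO) oxidation with the iodane as terminal oxidant stops at the aldehyde in the absence of water, and the acylated phenol is not attacked by the oxidant.

Step 4
Reactants: 5 2-methoxy-4-(3-oxopropyl)phenyl pivalate; 6 1-(triphenylphosphoranylidene)propan-2-one
Product: 7 (E)-6-(3-methoxy-4-pivaloyloxyphenyl)hex-3-en-2-one
Conditions: toluene, 80 °C
Reagents that add atoms: none
Why: Wittig olefination with a carbonyl-stabilised ylide, which is mild enough for an enolisable aldehyde and gives the E-enone through the favoured trans-oxaphosphetane.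

Step 5
Reactants: 7 (E)-6-(3-methoxy-4-pivaloyloxyphenyl)hex-3-en-2-one
Product: 8 (E)-6-(3-methoxy-4-pivaloyloxyphenyl)-2-(triethylsilyloxy)hexa-1,3-diene
Conditions: Et3SiOTf, Et3N, Et2O, 0 °C; pentane extraction, short column of Et3N-deactivated silica
Reagents that add atoms: triethylsilyl triflate, CC[Si](CC)(CC)OS(=O)(=O)C(F)(F)F
Why: Soft enolisation with silyl triflate and a tertiary amine: O-silylation of the carbonyl and removal of the more accessible α′-methyl proton give the cross-conjugated 2-silyloxydiene with the E-alkene untouched, the standard entry to such dienes from methyl enones.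

Step 6
Reactants: 9 syringaldehyde
Product: 10 3,5-dimethoxy-4-pivaloyloxybenzaldehyde
Conditions: PivCl, Et3N, DMAP (cat.), CH2Cl2, 0 °C to rt
Reagents that add atoms: pivaloyl chloride, CC(C)(C)C(=O)Cl
Why: DMAP-catalysed O-acylation, which masks an acidic phenol that would bind the chromium catalyst and removes the para oxygen donor that deactivates the formyl group.

Step 7
Reactants: 8 (E)-6-(3-methoxy-4-pivaloyloxyphenyl)-2-(triethylsilyloxy)hexa-1,3-diene; 10 3,5-dimethoxy-4-pivaloyloxybenzaldehyde
Product: 11 (2S,6S)-6-(3,5-dimethoxy-4-pivaloyloxyphenyl)-2-[2-(3-methoxy-4-pivaloyloxyphenyl)ethyl]-4-(triethylsilyloxy)-5,6-dihydro-2H-pyran (2,6-cis)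
Conditions: 8 (1.3 equiv), CrCl(C27H29NO2) (10 mol%), powdered 4 Å MS, acetone (minimum volume), rt, 2–3 d; filtration through deactivated silica
Reagents that add atoms: none
Why: The aldehyde oxygen binds the Lewis-acidic trivalent chromium centre and the polarised diene adds in a concerted but asynchronous hetero-Diels–Alder reaction, with C5–C6 formation from the nucleophilic CH2 terminus running ahead of O1–C2 closure. The closest known reaction type is this catalyst family's own cycloaddition of 4-substituted 2-silyloxydienes with aldehydes, aromatic ones included, so only the substrates are new. The dihydropyran ring closes intermolecularly by the [4+2] cycloaddition itself, both ring bonds forming in one event and the C3=C4 enol ether marking the former diene centre. C6 is set by the catalyst, whose indane and adamantyl groups leave one aldehyde face open, and C2 follows from the catalyst-enforced endo approach together with the E geometry of the diene C2=C3 bond, which places the two substituents cis. The regioselectivity needed is secured by the silyloxy group on C4, which makes C5 the donor terminus, and chemoselectivity is secured because the hindered pivalate carbonyls are neither good ligands nor heterodienophiles. Reactivity benefits from an aldehyde without a para donor, since the acylated oxygen is withdrawn from conjugation and both methoxy groups are meta to the formyl group.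

Step 8
Reactants: 11 cis-dihydropyran triethylsilyl enol ether
Product: 12 (2S,6S)-6-(3,5-dimethoxy-4-pivaloyloxyphenyl)-2-[2-(3-methoxy-4-pivaloyloxyphenyl)ethyl]oxan-4-one
Conditions: 1 M HCl, THF, 0 °C
Reagents that add atoms: none
Why: Acid hydrolysis of a silyl enol ether (protonation at C3, transfer of silicon to water) touches neither C2 nor C6, and because the diequatorial cis ketone is also the thermodynamic isomer a reversible retro-oxa-Michael event could not erode the configuration.

Step 9
Reactants: 12 cis-oxan-4-one bis-pivalate
Product: 13 (2S,4R,6S)-6-(3,5-dimethoxy-4-pivaloyloxyphenyl)-2-[2-(3-methoxy-4-pivaloyloxyphenyl)ethyl]oxan-4-ol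
Conditions: NaBH4, MeOH, −20 °C
Reagents that add atoms: none
Why: Substrate-controlled borohydride reduction: with both substituents equatorial the chair is locked and the small hydride attacks along the axial trajectory, which should place the new hydroxyl equatorial (4R) and cis to the C2 and C6 groups, while the aryl pivalates are left intact at low temperature.

Step 10
Reactants: 13 all-cis oxan-4-ol bis-pivalate
Product: 14 (2S,4R,6S)-6-(4-hydroxy-3,5-dimethoxyphenyl)-2-[2-(4-hydroxy-3-methoxyphenyl)ethyl]oxan-4-ol (CNP0302691.1)
Conditions: NaOMe, degassed MeOH, Ar, 0 °C to rt; then 1 M HCl to pH 5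
Reagents that add atoms: none
Why: Zemplén-type transesterification in which methoxide attacks the activated aryl esters and expels the phenoxides, the secondary alcohol and ring ether being inert and exclusion of air protecting the electron-rich phenoxides until acidification.

**Compound list**
1 | eugenol (4-allyl-2-methoxyphenol) | C=CCc1ccc(O)c(OC)c1 | starting material
2 | 4-allyl-2-methoxyphenyl pivalate | C=CCc1ccc(OC(=O)C(C)(C)C)c(OC)c1 | intermediate
3 | 9-[3-(3-methoxy-4-pivaloyloxyphenyl)propyl]-9-borabicyclo[3.3.1]nonane | COc1cc(CCCB2C3CCCC2CCC3)ccc1OC(=O)C(C)(C)C | intermediate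
4 | 4-(3-hydroxypropyl)-2-methoxyphenyl pivalate | COc1cc(CCCO)ccc1OC(=O)C(C)(C)C | intermediate
5 | 2-methoxy-4-(3-oxopropyl)phenyl pivalate | COc1cc(CCC=O)ccc1OC(=O)C(C)(C)C | intermediate
6 | 1-(triphenylphosphoranylidene)propan-2-one | CC(=O)C=P(c1ccccc1)(c1ccccc1)c1ccccc1 | starting material
7 | (E)-6-(3-methoxy-4-pivaloyloxyphenyl)hex-3-en-2-one | CC(=O)/C=C/CCc1ccc(OC(=O)C(C)(C)C)c(OC)c1 | intermediate
8 | (E)-6-(3-methoxy-4-pivaloyloxyphenyl)-2-(triethylsilyloxy)hexa-1,3-diene | C=C(O[Si](CC)(CC)CC)/C=C/CCc1ccc(OC(=O)C(C)(C)C)c(OC)c1 | intermediate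
9 | syringaldehyde (4-hydroxy-3,5-dimethoxybenzaldehyde) | COc1cc(C=O)cc(OC)c1O | starting material
10 | 3,5-dimethoxy-4-pivaloyloxybenzaldehyde | O=Cc1cc(OC)c(OC(=O)C(C)(C)C)c(OC)c1 | intermediate
11 | (2S,6S)-cis-6-(3,5-dimethoxy-4-pivaloyloxyphenyl)-2-[2-(3-methoxy-4-pivaloyloxyphenyl)ethyl]-4-(triethylsilyloxy)-5,6-dihydro-2H-pyran | COc1cc(CC[C@H]2C=C(O[Si](CC)(CC)CC)C[C@@H](c3cc(OC)c(OC(=O)C(C)(C)C)c(OC)c3)O2)ccc1OC(=O)C(C)(C)C | intermediate
12 | (2S,6S)-cis-6-(3,5-dimethoxy-4-pivaloyloxyphenyl)-2-[2-(3-methoxy-4-pivaloyloxyphenyl)ethyl]oxan-4-one | COc1cc(CC[C@H]2CC(=O)C[C@@H](c3cc(OC)c(OC(=O)C(C)(C)C)c(OC)c3)O2)ccc1OC(=O)C(C)(C)C | intermediate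
13 | (2S,4R,6S)-all-cis-6-(3,5-dimethoxy-4-pivaloyloxyphenyl)-2-[2-(3-methoxy-4-pivaloyloxyphenyl)ethyl]oxan-4-ol | COc1cc(CC[C@H]2C[C@@H](O)C[C@@H](c3cc(OC)c(OC(=O)C(C)(C)C)c(OC)c3)O2)ccc1OC(=O)C(C)(C)C | intermediate
14 | (2S,4R,6S)-6-(4-hydroxy-3,5-dimethoxyphenyl)-2-[2-(4-hydroxy-3-methoxyphenyl)ethyl]oxan-4-ol | COc1cc(CC[C@H]2C[C@@H](O)C[C@@H](c3cc(OC)c(O)c(OC)c3)O2)ccc1O | target

Total step count: 10. Longest linear sequence: 9 (steps 1–5 and 7–10).

**Steps most likely to fail**

Step 7. Turnover with an aromatic aldehyde may be slow. During a long reaction the diene can hydrolyse, and an uncatalysed or stepwise background pathway can erode face and endo selectivity. The fallback sets out from 8 and 10 and returns at 12, making the two ring bonds one after the other.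
- A Mukaiyama aldol addition of 8 to 10 is promoted by SiCl4 activated with a catalytic chiral binaphthyldiamine-derived bisphosphoramide (antipode chosen for the S carbinol; iPr2NEt, CH2Cl2, −78 °C). This system is at its best with aromatic aldehydes.
- After buffered aqueous work-up it should give (1S,4E)-1-(3,5-dimethoxy-4-pivaloyloxyphenyl)-1-hydroxy-7-(3-methoxy-4-pivaloyloxyphenyl)hept-4-en-3-one F1.
- Amberlyst-15 in CH2Cl2 then closes O1–C2 by a reversible 6-endo-trig oxa-Michael addition. Under that equilibrium the diequatorial cis ketone 12 is the favoured isomer.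

Step 5. γ-Deprotonation to the linear, fully conjugated dienol ether may compete, and the triethylsilyl dienol ether may hydrolyse during isolation. The fallback sets out from 5 and 10 and returns at 13, building the ring by a Prins cyclisation without any diene.
- Keck allylation of 5 (allyltributylstannane, Ti(OiPr)4/(R)-BINOL cat., 4 Å MS, CH2Cl2, −20 °C) should give 4-[(3S)-3-hydroxyhex-5-en-1-yl]-2-methoxyphenyl pivalate F2.
- Condensation of F2 with 10 in TFA/CH2Cl2 at 0 °C forms an oxocarbenium ion that cyclises through an all-equatorial chair. Equatorial capture by trifluoroacetate gives (2S,4R,6S)-6-(3,5-dimethoxy-4-pivaloyloxyphenyl)-2-[2-(3-methoxy-4-pivaloyloxyphenyl)ethyl]oxan-4-yl trifluoroacetate F3, so the C2 centre from the allylation controls C4 and C6.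
- Brief treatment with NaHCO3 in MeOH removes only the trifluoroacetate and gives 13.

Step 10. Methanolysis of the doubly ortho-flanked syringyl pivalate may be incomplete. Prolonged exposure to base risks air oxidation of the electron-rich phenoxides, or reversible opening of the C6–O1 bond through a para-quinone methide. The fallback sets out from 13 and returns at 14 by reductive rather than solvolytic ester cleavage. LiAlH4 in THF at 0 °C attacks both hindered esters irreversibly in an aprotic, air-free medium and holds the phenols as aluminium phenoxides until a mildly acidic work-up. No compound outside the list is made (entry F0).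

**Further compounds**
F1 | step 7 | (1S,4E)-1-(3,5-dimethoxy-4-pivaloyloxyphenyl)-1-hydroxy-7-(3-methoxy-4-pivaloyloxyphenyl)hept-4-en-3-one | COc1cc(CC/C=C/C(=O)C[C@@H](c2cc(OC)c(OC(=O)C(C)(C)C)c(OC)c2)O)ccc1OC(=O)C(C)(C)C
F2 | step 5 | 4-[(3S)-3-hydroxyhex-5-en-1-yl]-2-methoxyphenyl pivalate | COc1cc(CC[C@H](O)CC=C)ccc1OC(=O)C(C)(C)C
F3 | step 5 | (2S,4R,6S)-6-(3,5-dimethoxy-4-pivaloyloxyphenyl)-2-[2-(3-methoxy-4-pivaloyloxyphenyl)ethyl]oxan-4-yl trifluoroacetate | COc1cc(CC[C@H]2C[C@@H](OC(=O)C(F)(F)F)C[C@@H](c3cc(OC)c(OC(=O)C(C)(C)C)c(OC)c3)O2)ccc1OC(=O)C(C)(C)C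
F0 | step 10 | none | none
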